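The summer run at 0.50 M of L and the winter run at 0.75 M drew one curve in percent of the L charged: at 2.50 d they read X 53% and 51%, a gap of 2 percentage points against a scatter of 1.5 points. So I read the flask at 1.0 M from the means of both.

| setting | summer | winter | flask |
|---|---|---|---|
| L | 0.50 M | 0.75 M | 1.0 M |
| remark | run made earlier | run made earlier |  |
| time |  |  | 15 d |

| run | time / d | X / % | Z / % |
|---|---|---|---|
| summer | 0.125 | 53 | 13 |
| summer | 0.500 | 63 | 1 |
| summer | 2.50 | 53 | 0 |
| summer | 12.0 | 31 | 2 |
| winter | 0.125 | 54 | 15 |
| winter | 0.500 | 64 | 3 |
| winter | 2.50 | 51 | 0 |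
| winter | 12.0 | 33 | 2 |

(readings scatter by 1.5 percentage points)

- a reading or a percentage of Z counts all its forms, free or not

- the best time, 15 d at the latest, for X
- the amount of X, in percent of the L charged, at that time
- earliest time at which at least nineteen twentieths of that best amount are there, in d
- latest time at which they still are, in d

By 0.125 d X read 53.5%, a mean slope of 4.28 d⁻¹ in charges per day. The mean reading of cZ fell from 14.0% to 2.00% by 0.500 d while X rose, and I drew the knee from that fall:

kZ = ln(early cZ / later cZ) / elapsed time = 5.19 d⁻¹

Behind the knee I put the top near 0.500 d. The mean X there I call the ceiling, the mean of the two runs' highest readings of X in percent of the L charged: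

ceiling = 63.5%, give or take 1.1 points; window level = 60.3%

On the rising side I took cX as the early sum cX + cZ, 67.5%, minus a decaying cZ. On the falling side the mean readings of X fell at 0.0999 d⁻¹ up to 2.50 d:

opening = 0.254 d; closing = 1.01 d

Later the fall eased to half that rate, with X reading 32.0% at 12.0 d.

The forecast, holding that “the percentages look independent of concentration”, gave 64% at 0.6 d and a window from 0.34 d to 1.05 d, which opens later than my reckoning.

The flask gave 62.8% at 0.423 d, with the window from 0.229 d to 0.992 d.

    L ⇌ X (K = 73.0, k = 1.30 h⁻¹)
    L ⇌ Z (K = 1.20, k = 1.10 h⁻¹)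
    L ⇌ D (K = 190, k = 0.640 h⁻¹)
    L + Z ⇌ Q, settled at all times (K = 7.90 M⁻¹)

In the flask, just after the start, the forward rate of L to D was half the forward rate of L to X, kinetic control with D held more strongly than X at equilibrium, and at 0.423 d X stood at 62.8% beside D 34.8%, Z with its bound form 1.45% and L 0.861%. After that X fell to 36.6% by 7.50 d while D rose to 62.3% and L lay at 0.445%. The ceiling stood 0.70 points above the flask's best, less than the scatter of 1.5 points, and the neighbour flask at 0.60 M of L reached 63.0%.

(All runs stem from a simulated flask with made-up constants; scatter was added.)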